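**Assumption:** barbatolic acid has no stereocentres (it is achiral), so the "single enantiomer" requirement is moot and there is no stereochemistry to set. This route is designed from first principles and has not been run; the regiochemical and chemoselectivity claims rest on analogy to orsellinate chemistry.

## Retrosynthetic overview

1. The last step frees the ring-B CO2H from a 2,2,2-trichloroethyl (Tce) ester with Zn/AcOH. This avoids hydrogenolysis and base, both of which threaten the internal benzylic ester.
2. Both CHO groups are installed together by a double Rieche formylation at C3 of each 2,4-dihydroxybenzoate ring.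
3. The central ester comes from SN2 attack of orsellinate carboxylate on a ring-B benzylic bromide.
4. The bromide comes from orsellinic acid by acetylation, Tce ester formation and Wohl–Ziegler bromination.
5. No rings are formed; both benzene rings come from commercial orsellinic acid.

## Route

**Step 1**
Reactants: 1, orsellinic acid (2,4-dihydroxy-6-methylbenzoic acid); 2, acetic anhydride
Product: 3, 2,4-diacetoxy-6-methylbenzoic acid
Conditions: Ac2O, pyridine, cat. DMAP, 0 °C to rt; then H2O/THF to hydrolyse the mixed anhydride, dilute HCl work-up
Reagents that add atoms: acetic anhydride, CC(=O)OC(C)=O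
Why: Phenol O-acylation gives electron-poor aryl acetates that suppress ring bromination in step 3.

**Step 2**
Reactants: 3, 2,4-diacetoxy-6-methylbenzoic acid; 4, 2,2,2-trichloroethanol
Product: 5, 2,2,2-trichloroethyl 2,4-diacetoxy-6-methylbenzoate
Conditions: (COCl)2, cat. DMF, CH2Cl2, 0 °C to rt; concentrate; then Cl3CCH2OH, pyridine, cat. DMAP, CH2Cl2, 0 °C to rt
Reagents that add atoms: 2,2,2-trichloroethanol, OCC(Cl)(Cl)Cl
Why: Esterification via the acid chloride installs a Tce ester that is inert to radical bromination, HCl/MeOH and TiCl4 yet removable later by Zn.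

**Step 3**
Reactants: 5, Tce 2,4-diacetoxy-6-methylbenzoate; 6, N-bromosuccinimide
Product: 7, 2,2,2-trichloroethyl 2,4-diacetoxy-6-(bromomethyl)benzoate
Conditions: NBS (1.05 equiv), AIBN (5 mol %), PhCF3, reflux (stop at about 90 % conversion)
Reagents that add atoms: N-bromosuccinimide, O=C1CCC(=O)N1Br
Why: Wohl–Ziegler bromination hits the only benzylic C–H, since the ring is deactivated, no aldehyde is present, and the Tce CH2 is too electron-poor to react.

**Step 4**
Reactants: 7, benzylic bromide; 1, orsellinic acid (second portion, 1.1 equiv)
Product: 8, [3,5-diacetoxy-2-(2,2,2-trichloroethoxycarbonyl)phenyl]methyl 2,4-dihydroxy-6-methylbenzoate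
Conditions: KHCO3 (1.2 equiv), DMF, rt, 16 h
Reagents that add atoms: none (both reactants are incorporated)
Why: Bicarbonate ionises only the carboxylic acid, so carboxylate O-alkylation (SN2) builds the benzylic ester without phenol alkylation, as in benzyl orsellinate preparations.

**Step 5**
Reactants: 8, diacetate diester
Product: 9, [3,5-dihydroxy-2-(2,2,2-trichloroethoxycarbonyl)phenyl]methyl 2,4-dihydroxy-6-methylbenzoate
Conditions: HCl (generated from AcCl) in MeOH/CH2Cl2, rt
Reagents that add atoms: none
Why: Acid-catalysed transesterification removes the unhindered aryl acetates, while the two 2,6-disubstituted benzoate esters are sterically shielded from methanolysis.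

**Step 6**
Reactants: 9, tetraphenol diester; 10, dichloromethyl methyl ether
Product: 11, [4-formyl-3,5-dihydroxy-2-(2,2,2-trichloroethoxycarbonyl)phenyl]methyl 3-formyl-2,4-dihydroxy-6-methylbenzoate (Tce barbatolate)
Conditions: TiCl4 (8 equiv), Cl2CHOMe (3 equiv), CH2Cl2, 0 °C to rt; then 1 M HCl; chromatograph away minor 5-formyl isomers
Reagents that add atoms: dichloromethyl methyl ether, COC(Cl)Cl; water, O (hydrolysis of the chloro ether to CHO)
Why: Rieche formylation of titanium-chelated 2,4-dihydroxybenzoates goes mainly at C3, between the two oxygens, and each ring is deactivated after one formylation so it stops at the dialdehyde.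

**Step 7**
Reactants: 11, Tce barbatolate
Product: 12, barbatolic acid
Conditions: activated Zn dust (10–20 equiv), AcOH/THF 1:1, 0 °C to rt, 1–2 h; filter, dilute HCl work-up
Reagents that add atoms: none
Why: Reductive β-elimination of the Tce ester (loss of 1,1-dichloroethene) frees the acid under mildly acidic conditions that leave the benzylic ester, the hydrogen-bonded aryl aldehydes and the phenols intact.

## Compound list

1 | orsellinic acid (2,4-dihydroxy-6-methylbenzoic acid) | Cc1cc(O)cc(O)c1C(=O)O | starting material (used in steps 1 and 4)
2 | acetic anhydride | CC(=O)OC(C)=O | starting material (reagent)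
3 | 2,4-diacetoxy-6-methylbenzoic acid | Cc1cc(OC(C)=O)cc(OC(C)=O)c1C(=O)O | intermediate
4 | 2,2,2-trichloroethanol | OCC(Cl)(Cl)Cl | starting material (reagent)
5 | 2,2,2-trichloroethyl 2,4-diacetoxy-6-methylbenzoate | Cc1cc(OC(C)=O)cc(OC(C)=O)c1C(=O)OCC(Cl)(Cl)Cl | intermediate
6 | N-bromosuccinimide | O=C1CCC(=O)N1Br | starting material (reagent)
7 | 2,2,2-trichloroethyl 2,4-diacetoxy-6-(bromomethyl)benzoate | BrCc1cc(OC(C)=O)cc(OC(C)=O)c1C(=O)OCC(Cl)(Cl)Cl | intermediate
8 | [3,5-diacetoxy-2-(2,2,2-trichloroethoxycarbonyl)phenyl]methyl 2,4-dihydroxy-6-methylbenzoate | Cc1cc(O)cc(O)c1C(=O)OCc1cc(OC(C)=O)cc(OC(C)=O)c1C(=O)OCC(Cl)(Cl)Cl | intermediate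
9 | [3,5-dihydroxy-2-(2,2,2-trichloroethoxycarbonyl)phenyl]methyl 2,4-dihydroxy-6-methylbenzoate | Cc1cc(O)cc(O)c1C(=O)OCc1cc(O)cc(O)c1C(=O)OCC(Cl)(Cl)Cl | intermediate
10 | dichloromethyl methyl ether | COC(Cl)Cl | starting material (reagent)
11 | [4-formyl-3,5-dihydroxy-2-(2,2,2-trichloroethoxycarbonyl)phenyl]methyl 3-formyl-2,4-dihydroxy-6-methylbenzoate | Cc1cc(O)c(C=O)c(O)c1C(=O)OCc1cc(O)c(C=O)c(O)c1C(=O)OCC(Cl)(Cl)Cl | intermediate
12 | barbatolic acid | Cc1cc(O)c(C=O)c(O)c1C(=O)OCc1cc(O)c(C=O)c(O)c1C(=O)O | target

## Summary

Total steps: 7.
Longest linear sequence: 7 (orsellinic acid 1 to 12; a second portion of 1 enters at step 4).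

Steps most likely to fail, each with a fallback that changes the approach:

1. **Step 6, double Rieche formylation.** Each ring can give some 5-formyl isomer, and the four possible regioisomeric dialdehydes may be hard to separate. Fallback: set the regiochemistry on the monomers before coupling. Make haematommic acid separately (benzyl orsellinate, Rieche, then hydrogenolysis), deacetylate and formylate bromide 7 on its own, purify each, and then couple the two aldehyde-bearing fragments by the step 4 alkylation.
2. **Step 3, benzylic bromination.** The electron-poor toluene may react slowly, over-brominate, or show aryl acetate side reactions. Fallback: avoid C–H bromination by starting ring B from 3,5-dihydroxybenzyl alcohol, which already carries the benzylic oxygen. After MOM protection, introduce the carboxyl by C2 bromination, Br–Li exchange and carboxylation, and the formyl by directed ortho-metalation between the two OMOM groups with DMF.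
3. **Step 7, Zn/AcOH release of the acid.** Zinc may partly reduce the aldehydes, or the freed acid may lactonise to the phthalide and expel haematommic acid. Fallback: use an allyl ester instead of Tce. Brominate acid 3 first, then esterify the bromomethyl acid chloride with allyl alcohol, and unmask at the end with Pd(PPh3)4/PhSiH3 under neutral, non-reductive conditions.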